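The γ-lactone ring is cut at its CH2–CH(OO) bond (C2–C3) and its ring O–C(CH3) bond (O–C4): C3 becomes an aldehyde carbon and C4 the tertiary carbon of an epoxide. In one flask, Z-selective Horner–Wadsworth–Emmons olefination of (R)-2-methyloxirane-2-carbaldehyde forms C2–C3, and the ester carbonyl then opens the epoxide at C4 with inversion (O–C4). This gives a butenolide whose quaternary C4 derives from bought (S)-2-methylglycidol. The feature exploited is the cis-fused lactone/1,2-dioxane junction C3–C4: the butenolide later accepts the peroxide oxygen at C3, and the bicyclic peroxycarbenium ion sets the chain-bearing C6 by axial allylation.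

Key step: step 2

Remark: plakortolide numbering is used for all intermediates: C1 lactone carbonyl, C2 lactone CH2, C3 peroxy CH, C4 methyl-bearing lactone carbon, C5 ring CH2, C6 chain-bearing peroxy carbon.
Assumption: (S)-2-methylglycidol is bought enantiopure (it is also the product of asymmetric epoxidation of 2-methylprop-2-en-1-ol).

Step 1
Reactants: 1 (S)-2-methylglycidol [(2S)-(2-methyloxiran-2-yl)methanol]
Product: 2 (R)-2-methyloxirane-2-carbaldehyde
Conditions: TEMPO (10 mol%), PhI(OAc)2, CH2Cl2, 0 °C to rt; aqueous NaHCO3 wash; dried solution used at once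
Reagents that add atoms: none
Why: The nitroxyl-catalysed oxidation of a primary epoxy alcohol (TEMPO/PhI(OAc)2 oxidation) should stop at the aldehyde and cannot epimerise the quaternary epoxide carbon, whose descriptor changes from S to R only because CHO outranks the ring CH2.

Step 2
Reactants: 2 (R)-2-methyloxirane-2-carbaldehyde; 3 ethyl 2-(diphenoxyphosphoryl)acetate
Product: 5 (R)-5-(hydroxymethyl)-5-methylfuran-2(5H)-one, via Z-epoxy enoate 4 (not isolated)
Conditions: 3 (1.1 equiv), NaH, THF, −78 to 0 °C; then camphorsulfonic acid (0.3 equiv), H2O (3 equiv), 0 °C to rt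
Reagents that add atoms: water, SMILES O
Why: The sodium phosphonate anion of 3 adds to aldehyde 2 and the oxaphosphetane collapses to Z-enoate 4, which forms the C2–C3 bond; acid then activates the epoxide, the ester carbonyl oxygen attacks the tertiary carbon C4 from the face opposite the epoxide oxygen, and water expels ethanol from the alkoxyfuranylium ion, which forms the ring O–C4 bond and frees the C5 hydroxyl. The closest known reaction type is the Z-selective Horner–Wadsworth–Emmons olefination of 2,3-epoxy aldehydes followed by acid-mediated lactonisation of the cis-epoxy enoates to γ-(hydroxyalkyl)butenolides. The lactone closes in the 5-exo-tet mode at the epoxide, the competing 6-endo mode requiring attack at the primary carbon C5. C4 is the only new stereocentre and is controlled by the bought epoxide centre through stereospecific inversion, so that (S)-configured C4 of 4 becomes (R)-configured C4 of 5, the arrangement required in the target. The step needs Z geometry, which the diaryl phosphonate at −78 °C should secure (the E isomer cannot lactonise and is removed), and opening at C4, which the tertiary, cation-stabilising carbon and the five-membered transition state should secure.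

Step 3
Reactants: 5 (R)-5-(hydroxymethyl)-5-methylfuran-2(5H)-one
Product: 6 (R)-2-methyl-5-oxo-2,5-dihydrofuran-2-carbaldehyde
Conditions: Dess–Martin periodinane, CH2Cl2, 0 °C to rt
Reagents that add atoms: none
Why: Dess–Martin oxidation of the neopentyl-type primary alcohol should give the non-enolisable α-acyloxy aldehyde without touching the butenolide or the quaternary centre.

Step 4
Reactants: 7 1,1-dimethoxyethane; 8 triphenylphosphine
Product: 9 (1-methoxyethyl)triphenylphosphonium tetrafluoroborate (racemic)
Conditions: HBF4·OEt2 (1 equiv), CH2Cl2, 0 °C to rt; salt precipitated with Et2O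
Reagents that add atoms: tetrafluoroboric acid (as its diethyl ether complex), SMILES [H+].F[B-](F)(F)F
Why: Protonation of the acetal, loss of methanol and capture of the oxocarbenium ion by the phosphine (α-alkoxyalkylphosphonium salt formation) should give the salt as a racemate, its stereocentre being lost in the ylide.

Step 5
Reactants: 6 (R)-2-methyl-5-oxo-2,5-dihydrofuran-2-carbaldehyde; 9 (1-methoxyethyl)triphenylphosphonium tetrafluoroborate
Product: 11 (R)-5-(2-methoxyprop-1-en-1-yl)-5-methylfuran-2(5H)-one (E/Z mixture), via phosphorus ylide 10 (not isolated)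
Conditions: 9, KN(SiMe3)2, THF, −78 °C; then 6, −78 to −20 °C
Reagents that add atoms: none
Why: Wittig olefination with the α-methoxy ylide should turn the hindered but strongly electrophilic aldehyde into the methyl enol ether (a masked C6 methyl ketone) faster than the ylide adds to the butenolide, and the enol ether geometry is irrelevant.

Step 6
Reactants: 11 (R)-5-(2-methoxyprop-1-en-1-yl)-5-methylfuran-2(5H)-one
Product: 12 (5S)-5-(2-hydroperoxy-2-methoxypropyl)-5-methylfuran-2(5H)-one (both C6 epimers)
Conditions: anhydrous H2O2 in Et2O (5 equiv), pyridinium p-toluenesulfonate (5 mol%), 0 °C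
Reagents that add atoms: hydrogen peroxide, SMILES OO
Why: Acid-catalysed Markovnikov addition of H2O2 to the enol ether (perhydrolysis through the C6 oxocarbenium ion) should give the α-methoxy hydroperoxide, whose new C6 centre forms without control and is erased again in step 8.

Step 7
Reactants: 12 (5S)-5-(2-hydroperoxy-2-methoxypropyl)-5-methylfuran-2(5H)-one
Product: 13 (4aS,7aS)-3-methoxy-3,4a-dimethyl-3,4,4a,7a-tetrahydrofuro[3,2-c][1,2]dioxin-6(7H)-one (cis-fused peroxyketal lactone with OCH3 and CH3 at C6, both C6 epimers)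
Conditions: Et2NH (0.5 equiv), CF3CH2OH, rt
Reagents that add atoms: none
Why: Amine-promoted intramolecular oxa-Michael addition (6-exo-trig) of the hydroperoxide to the butenolide should close the 1,2-dioxane, and C3 is set by C4 because the five-membered lactone can only be cis-fused, the peroxide oxygen entering on the face of the C5 arm.

Step 8
Reactants: 13 cis-fused peroxyketal lactone; 14 allyltrimethylsilane
Product: 15 (3R,4aS,7aS)-3,4a-dimethyl-3-(prop-2-en-1-yl)-3,4,4a,7a-tetrahydrofuro[3,2-c][1,2]dioxin-6(7H)-one (allyl and CH3 at C6, allyl cis to the lactone oxygen at C4)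
Conditions: 14 (3 equiv), Me3SiOTf (0.2 equiv), CH2Cl2, −78 °C
Reagents that add atoms: none
Why: Me3SiOTf should ionise the exocyclic C6–OCH3 bond to the cyclic peroxycarbenium ion, which allyltrimethylsilane captures (Hosomi–Sakurai allylation) by axial attack on the half-chair that keeps the C4 methyl and C2 equatorial, that is syn to the axial lactone oxygen and anti to the C4 methyl, so that allyl ends cis to the lactone and the C6 methyl trans (6R in plakortolide numbering).

Step 9
Reactants: 16 (4-bromophenoxy)(tert-butyl)dimethylsilane; 17 8-bromooct-1-ene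
Product: 19 tert-butyldimethyl[4-(oct-7-en-1-yl)phenoxy]silane, via aryl Grignard reagent 18 (not isolated)
Conditions: 16, Mg, THF, reflux; then 17, Li2CuCl4 (3 mol%), THF, 0 °C
Reagents that add atoms: none
Why: Copper-catalysed cross-coupling of the aryl Grignard reagent with the primary alkyl bromide (Kumada-type sp2–sp3 coupling) should give the ω-aryl alkene, the aryl silyl ether and the terminal alkene being inert.

Step 10
Reactants: 15 C6-allyl peroxylactone; 19 tert-butyldimethyl[4-(oct-7-en-1-yl)phenoxy]silane
Product: 20 (3R,4aS,7aS)-3-{9-[4-(tert-butyldimethylsilyloxy)phenyl]non-2-en-1-yl}-3,4a-dimethyl-3,4,4a,7a-tetrahydrofuro[3,2-c][1,2]dioxin-6(7H)-one (E/Z mixture)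
Conditions: second-generation Grubbs catalyst RuCl2(=CHPh)(PCy3)(H2IMes) (5 mol%), 19 (3 equiv), CH2Cl2, 40 °C
Reagents that add atoms: none
Why: Olefin cross-metathesis of two terminal alkenes should join the side chain with loss of ethene, the dialkyl peroxide and the lactone being tolerated by the ruthenium carbene and the alkene geometry being irrelevant.

Step 11
Reactants: 20 unsaturated silyl-protected peroxylactone
Product: 21 (3R,4aS,7aS)-3-{9-[4-(tert-butyldimethylsilyloxy)phenyl]nonyl}-3,4a-dimethyl-3,4,4a,7a-tetrahydrofuro[3,2-c][1,2]dioxin-6(7H)-one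
Conditions: KO2C–N=N–CO2K (10 equiv), AcOH (20 equiv), MeOH–pyridine, 0 °C to rt
Reagents that add atoms: none
Why: Diimide reduction (concerted syn transfer of two hydrogens) should saturate the disubstituted alkene and leave the O–O bond, which would not survive catalytic hydrogenation, untouched.

Step 12
Reactants: 21 silyl-protected plakortolide F
Product: 22 plakortolide F
Conditions: Bu4NF, AcOH, THF, 0 °C
Reagents that add atoms: none
Why: Fluoride-mediated desilylation of the aryl silyl ether, buffered with acetic acid to spare the lactone and the peroxide, should release the phenol without affecting any stereocentre.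

Compound list
1 | (S)-2-methylglycidol, (2S)-(2-methyloxiran-2-yl)methanol | OC[C@@]1(C)CO1 | starting material
2 | (R)-2-methyloxirane-2-carbaldehyde | O=C[C@@]1(C)CO1 | intermediate
3 | ethyl 2-(diphenoxyphosphoryl)acetate | CCOC(=O)CP(=O)(Oc1ccccc1)Oc1ccccc1 | starting material
4 | ethyl (Z)-3-[(2S)-2-methyloxiran-2-yl]prop-2-enoate | CCOC(=O)/C=C\[C@@]1(C)CO1 | intermediate
5 | (R)-5-(hydroxymethyl)-5-methylfuran-2(5H)-one | O=C1C=C[C@](C)(CO)O1 | intermediate
6 | (R)-2-methyl-5-oxo-2,5-dihydrofuran-2-carbaldehyde | O=C1C=C[C@](C)(C=O)O1 | intermediate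
7 | 1,1-dimethoxyethane | CC(OC)OC | starting material
8 | triphenylphosphine | c1ccc(cc1)P(c1ccccc1)c1ccccc1 | starting material
9 | (1-methoxyethyl)triphenylphosphonium tetrafluoroborate (racemic) | COC(C)[P+](c1ccccc1)(c1ccccc1)c1ccccc1.F[B-](F)(F)F | intermediate
10 | (1-methoxyethylidene)triphenylphosphorane | COC(C)=P(c1ccccc1)(c1ccccc1)c1ccccc1 | intermediate
11 | (R)-5-(2-methoxyprop-1-en-1-yl)-5-methylfuran-2(5H)-one (E/Z mixture) | O=C1C=C[C@](C)(C=C(C)OC)O1 | intermediate
12 | (5S)-5-(2-hydroperoxy-2-methoxypropyl)-5-methylfuran-2(5H)-one (both C6 epimers) | O=C1C=C[C@](C)(CC(C)(OC)OO)O1 | intermediate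
13 | (4aS,7aS)-3-methoxy-3,4a-dimethyl-3,4,4a,7a-tetrahydrofuro[3,2-c][1,2]dioxin-6(7H)-one (both C6 epimers) | COC1(C)C[C@]2(C)OC(=O)C[C@@H]2OO1 | intermediate
14 | allyltrimethylsilane | C=CC[Si](C)(C)C | starting material
15 | (3R,4aS,7aS)-3,4a-dimethyl-3-(prop-2-en-1-yl)-3,4,4a,7a-tetrahydrofuro[3,2-c][1,2]dioxin-6(7H)-one | C[C@@]1(CC=C)C[C@]2(C)OC(=O)C[C@@H]2OO1 | intermediate
16 | (4-bromophenoxy)(tert-butyl)dimethylsilane | CC(C)(C)[Si](C)(C)Oc1ccc(Br)cc1 | starting material
17 | 8-bromooct-1-ene | C=CCCCCCCBr | starting material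
18 | [4-(tert-butyldimethylsilyloxy)phenyl]magnesium bromide | CC(C)(C)[Si](C)(C)Oc1ccc([Mg]Br)cc1 | intermediate
19 | tert-butyldimethyl[4-(oct-7-en-1-yl)phenoxy]silane | C=CCCCCCCc1ccc(O[Si](C)(C)C(C)(C)C)cc1 | intermediate
20 | (3R,4aS,7aS)-3-{9-[4-(tert-butyldimethylsilyloxy)phenyl]non-2-en-1-yl}-3,4a-dimethyl-3,4,4a,7a-tetrahydrofuro[3,2-c][1,2]dioxin-6(7H)-one (E/Z mixture) | C[C@@]1(CC=CCCCCCCc2ccc(O[Si](C)(C)C(C)(C)C)cc2)C[C@]2(C)OC(=O)C[C@@H]2OO1 | intermediate
21 | (3R,4aS,7aS)-3-{9-[4-(tert-butyldimethylsilyloxy)phenyl]nonyl}-3,4a-dimethyl-3,4,4a,7a-tetrahydrofuro[3,2-c][1,2]dioxin-6(7H)-one | C[C@@]1(CCCCCCCCCc2ccc(O[Si](C)(C)C(C)(C)C)cc2)C[C@]2(C)OC(=O)C[C@@H]2OO1 | intermediate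
22 | plakortolide F, (3R,4aS,7aS)-3-[9-(4-hydroxyphenyl)nonyl]-3,4a-dimethyl-3,4,4a,7a-tetrahydrofuro[3,2-c][1,2]dioxin-6(7H)-one | C[C@@]1(CCCCCCCCCc2ccc(O)cc2)C[C@]2(C)OC(=O)C[C@@H]2OO1 | target

Total step count: 12. Longest linear sequence: 10 steps (steps 1, 2, 3, 5, 6, 7, 8, 10, 11, 12); steps 4 and 9 prepare the two side reagents.

Steps most likely to fail

Step 8. The Lewis acid may ionise the ring C6–O bond or fragment the peroxide instead of removing methoxide, and axial attack may not discriminate the two faces of the peroxycarbenium ion well enough. The fallback sets out from 6 (with Grignard reagent 18) and comes back at 21; it makes the peroxide by radical hydroperoxidation and accepts an uncontrolled C6. Reagent 18 is coupled with excess 1,9-dibromononane (Li2CuCl4, THF) to give [4-(9-bromononyl)phenoxy](tert-butyl)dimethylsilane F1. Ethylidenetriphenylphosphorane (from ethyltriphenylphosphonium bromide and BuLi) is alkylated with F1 to the secondary salt {11-[4-(tert-butyldimethylsilyloxy)phenyl]undecan-2-yl}triphenylphosphonium bromide F2. Its ylide (BuLi, THF, −78 °C) is condensed with aldehyde 6 to the trisubstituted alkene (R)-5-{11-[4-(tert-butyldimethylsilyloxy)phenyl]-2-methylundec-1-en-1-yl}-5-methylfuran-2(5H)-one F3. Mukaiyama–Isayama hydroperoxysilylation (Co(thd)2 with thd = 2,2,6,6-tetramethylheptane-3,5-dionate, O2, Et3SiH) places the peroxide at the tertiary carbon and should give the triethylsilyl peroxide (5S)-5-{11-[4-(tert-butyldimethylsilyloxy)phenyl]-2-methyl-2-[(triethylsilyl)peroxy]undecyl}-5-methylfuran-2(5H)-one F4 as both C6 epimers. Acid methanolysis of the O–Si bond and then Et2NH in CF3CH2OH close the dioxane to 21 and its C6 epimer (3S,4aS,7aS)-3-{9-[4-(tert-butyldimethylsilyloxy)phenyl]nonyl}-3,4a-dimethyl-3,4,4a,7a-tetrahydrofuro[3,2-c][1,2]dioxin-6(7H)-one F5, which are separated by chromatography.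

Step 5. The α-methoxy ylide may decompose, or add in conjugate fashion to the butenolide, before it reaches the hindered aldehyde. The fallback sets out from 6 and comes back at 12. Wittig reaction of 6 with the more robust ethylidenetriphenylphosphorane should give (S)-5-methyl-5-[(Z)-prop-1-en-1-yl]furan-2(5H)-one F6. Wacker oxidation (PdCl2, CuCl, O2, DMF–H2O), which should place the carbonyl at the carbon remote from the quaternary C–O centre, gives the methyl ketone (S)-5-methyl-5-(2-oxopropyl)furan-2(5H)-one F7. Urea–H2O2 with Sc(OTf)3 in MeOH then converts the ketone into the methoxy hydroperoxide 12.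

Step 2. The olefination may lose Z selectivity (the E-enoate cannot lactonise), and the acid may open the epoxide at C5 or through water and lead to the six-membered lactone. The fallback sets out from 2 and comes back at 5. Aldol addition of the lithium enolate of tert-butyl acetate (LiN(iPr)2, THF, −78 °C) to 2 should give tert-butyl 3-hydroxy-3-[(2R)-2-methyloxiran-2-yl]propanoate F8, with no alkene geometry to control. CF3CO2H then lets the ester carbonyl open the epoxide at C4 (5-exo, inversion, loss of 2-methylpropene) to (5S)-4-hydroxy-5-(hydroxymethyl)-5-methyloxolan-2-one F9. Acetylation (Ac2O, pyridine) gives the diacetate [(2S)-3-(acetyloxy)-2-methyl-5-oxooxolan-2-yl]methyl acetate F10. DBU eliminates the β-acetoxy group to [(2R)-2-methyl-5-oxo-2,5-dihydrofuran-2-yl]methyl acetate F11, and acid methanolysis (HCl, MeOH) returns 5.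

Further compounds
F1 | step 8 | [4-(9-bromononyl)phenoxy](tert-butyl)dimethylsilane | BrCCCCCCCCCc1ccc(O[Si](C)(C)C(C)(C)C)cc1
F2 | step 8 | {11-[4-(tert-butyldimethylsilyloxy)phenyl]undecan-2-yl}triphenylphosphonium bromide | CC(CCCCCCCCCc1ccc(O[Si](C)(C)C(C)(C)C)cc1)[P+](c1ccccc1)(c1ccccc1)c1ccccc1.[Br-]
F3 | step 8 | (R)-5-{11-[4-(tert-butyldimethylsilyloxy)phenyl]-2-methylundec-1-en-1-yl}-5-methylfuran-2(5H)-one (E/Z mixture) | O=C1C=C[C@](C)(C=C(C)CCCCCCCCCc2ccc(O[Si](C)(C)C(C)(C)C)cc2)O1
F4 | step 8 | (5S)-5-{11-[4-(tert-butyldimethylsilyloxy)phenyl]-2-methyl-2-[(triethylsilyl)peroxy]undecyl}-5-methylfuran-2(5H)-one (both C6 epimers) | O=C1C=C[C@](C)(CC(C)(CCCCCCCCCc2ccc(O[Si](C)(C)C(C)(C)C)cc2)OO[Si](CC)(CC)CC)O1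
F5 | step 8 | (3S,4aS,7aS)-3-{9-[4-(tert-butyldimethylsilyloxy)phenyl]nonyl}-3,4a-dimethyl-3,4,4a,7a-tetrahydrofuro[3,2-c][1,2]dioxin-6(7H)-one | C[C@]1(CCCCCCCCCc2ccc(O[Si](C)(C)C(C)(C)C)cc2)C[C@]2(C)OC(=O)C[C@@H]2OO1
F6 | step 5 | (S)-5-methyl-5-[(Z)-prop-1-en-1-yl]furan-2(5H)-one | O=C1C=C[C@](C)(/C=C\C)O1
F7 | step 5 | (S)-5-methyl-5-(2-oxopropyl)furan-2(5H)-one | O=C1C=C[C@](C)(CC(C)=O)O1
F8 | step 2 | tert-butyl 3-hydroxy-3-[(2R)-2-methyloxiran-2-yl]propanoate (both carbinol epimers) | CC(C)(C)OC(=O)CC(O)[C@@]1(C)CO1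
F9 | step 2 | (5S)-4-hydroxy-5-(hydroxymethyl)-5-methyloxolan-2-one (both carbinol epimers) | O=C1CC(O)[C@](C)(CO)O1
F10 | step 2 | [(2S)-3-(acetyloxy)-2-methyl-5-oxooxolan-2-yl]methyl acetate (both epimers at the acetoxy carbon) | O=C1CC(OC(C)=O)[C@](C)(COC(C)=O)O1
F11 | step 2 | [(2R)-2-methyl-5-oxo-2,5-dihydrofuran-2-yl]methyl acetate | O=C1C=C[C@](C)(COC(C)=O)O1
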